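**Strategy.** The isoflavan is disconnected at C3–C4. Because the 2'-oxygen of ring B sits ortho to C1', an ether from that oxygen to the ring A benzylic carbon (future C4) holds a C4–H bond in 1,5-relationship to a carbene at C3. One enantioselective rhodium-carbene C–H insertion on aryldiazoacetate 7 (ring B, C3 and the future C2 as ester; ring A attached through O2'–C4) therefore forms C3–C4, closes a cis-2-aryl-2,3-dihydrobenzofuran and sets C3. Chroman closure to a pterocarpan and hydrogenolysis of the temporary C4–O2' bond then give the (3R)-isoflavan; the reverse prenyl group enters by aromatic Claisen rearrangement.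

Key step: step 6

Assumption: isoflavan numbering is used (O1, C2, C3, C4, ring A = chroman benzo ring, ring B = C1'–C6'); the S-configured catalyst is taken to give the (2R,3S) cis ester, as it does with simpler ortho-benzyloxy aryldiazoacetates, and the mirror-image catalyst would be used if the sense of induction on 7 proved opposite.

Protecting-group plan: the 4'-oxygen carries TIPS (put on by steric discrimination) and the 7-oxygen carries benzyl (lost in the hydrogenolysis), so that after ring opening the 7- and 2'-phenols are capped together as pivalates and the 4'-silyl ether is the only site that fluoride converts into the prenyl ether.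

**Step 1**
Reactants: 1 4-(benzyloxy)-2-hydroxybenzaldehyde
Product: 2 5-(benzyloxy)-2-formylphenyl pivalate
Conditions: PivCl, Et3N, DMAP (cat.), CH2Cl2, 0 °C to rt
Reagents that add atoms: pivaloyl chloride, CC(C)(C)C(Cl)=O
Why: DMAP-catalysed O-acylation of the phenol; the hindered pivalate resists O-to-O acyl migration and is removed later together with the ester reduction.

**Step 2**
Reactants: 2 5-(benzyloxy)-2-formylphenyl pivalate
Product: 3 5-(benzyloxy)-2-(hydroxymethyl)phenyl pivalate
Conditions: NaBH4, THF–MeOH, −20 °C; AcOH quench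
Reagents that add atoms: none
Why: Chemoselective borohydride reduction of the aldehyde, with low temperature and an acidic quench to keep the pivaloyl group from moving to the new benzylic alkoxide.

**Step 3**
Reactants: 4 methyl 2-(2,4-dihydroxyphenyl)acetate
Product: 5 methyl 2-[2-hydroxy-4-(triisopropylsilyloxy)phenyl]acetate
Conditions: TIPSCl (1.0 equiv), imidazole, CH2Cl2–DMF, −20 to 0 °C
Reagents that add atoms: triisopropylsilyl chloride, CC(C)[Si](Cl)(C(C)C)C(C)C
Why: Phenol silylation in which the bulky chloride should prefer the 4-hydroxyl (two ortho hydrogens) over the 2-hydroxyl, which is flanked by the CH2CO2Me arm and can hydrogen-bond to the ester carbonyl.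

**Step 4**
Reactants: 3 5-(benzyloxy)-2-(hydroxymethyl)phenyl pivalate; 5 methyl 2-[2-hydroxy-4-(triisopropylsilyloxy)phenyl]acetate
Product: 6 methyl 2-{2-[4-(benzyloxy)-2-(pivaloyloxy)benzyloxy]-4-(triisopropylsilyloxy)phenyl}acetate
Conditions: PPh3, DIAD, THF, 0 °C to rt
Reagents that add atoms: none
Why: Mitsunobu etherification of a phenol with a primary benzylic alcohol under neutral conditions, which avoids a labile benzyl bromide, base-mediated C-alkylation of the arylacetate, lactonisation and pivaloyl transfer.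

**Step 5**
Reactants: 6 methyl 2-{2-[4-(benzyloxy)-2-(pivaloyloxy)benzyloxy]-4-(triisopropylsilyloxy)phenyl}acetate
Product: 7 methyl 2-diazo-2-{2-[4-(benzyloxy)-2-(pivaloyloxy)benzyloxy]-4-(triisopropylsilyloxy)phenyl}acetate
Conditions: p-ABSA, DBU, anhydrous MeCN, 0 °C to rt
Reagents that add atoms: 4-acetamidobenzenesulfonyl azide, CC(=O)Nc1ccc(cc1)S(=O)(=O)N=[N+]=[N-]
Why: Regitz diazo transfer to the benzylic ester enolate, the standard entry to aryldiazoacetates; under anhydrous conditions the aryl silyl ether and the pivalate should survive the amidine base.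

**Step 6**
Reactants: 7 methyl 2-diazo-2-{2-[4-(benzyloxy)-2-(pivaloyloxy)benzyloxy]-4-(triisopropylsilyloxy)phenyl}acetate
Product: 8 methyl (2R,3S)-2-[4-(benzyloxy)-2-(pivaloyloxy)phenyl]-6-(triisopropylsilyloxy)-2,3-dihydrobenzofuran-3-carboxylate (cis)
Conditions: dirhodium tetrakis[N-phthaloyl-(S)-tert-leucinate], Rh2(S-PTTL)4 (2 mol %), toluene, −78 to −60 °C, slow addition of 7
Reagents that add atoms: none
Why: Rh2(S-PTTL)4 expels N2 from 7 to give a donor–acceptor rhodium carbene at C3, which inserts through a concerted, asynchronous three-centre (hydride-transfer-like) transition state into one of the two enantiotopic C–H bonds of the O2'–CH2 group and so forms C3–C4. The closest known reaction type is the enantioselective intramolecular C–H insertion of ortho-benzyloxy aryldiazoacetates under chiral divalent rhodium carboxylate catalysis, which gives cis-2-aryl-2,3-dihydrobenzofuran-3-carboxylates. The dihydrofuran ring closes by 1,5-insertion, the carbene carbon and the C–H carbon being linked through C1', C2' and O2', and no other ring size is within reach of the tether. Both new stereocentres (benzofuran C3 = isoflavan C3, benzofuran C2 = isoflavan C4) are set in this single transition state by the chiral pocket of the four N-phthaloyl-tert-leucinate ligands, which selects the carbene face and the C–H bond so that ring A and the ester end up cis; C4 is reduced to CH2 in step 9, so only C3 persists (S here, R in the isoflavan after the change in substituent priorities). The step needs chemoselectivity, cis diastereoselectivity and enantioselectivity: the targeted C–H bond is the only one five atoms from the carbene and is activated by the ether oxygen and the electron-rich 4-benzyloxyphenyl ring, the small methyl ester matches the substrates for which this catalyst class is selective, and low temperature in toluene should suppress Buchner-type attack on ring A and keep the kinetically formed cis ester from epimerising.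

**Step 7**
Reactants: 8 methyl (2R,3S)-2-[4-(benzyloxy)-2-(pivaloyloxy)phenyl]-6-(triisopropylsilyloxy)-2,3-dihydrobenzofuran-3-carboxylate
Product: 9 5-(benzyloxy)-2-[(2R,3R)-3-(hydroxymethyl)-6-(triisopropylsilyloxy)-2,3-dihydrobenzofuran-2-yl]phenol
Conditions: LiAlH4, THF, −20 to 0 °C; Rochelle salt work-up
Reagents that add atoms: none
Why: Hydride reduction turns the methyl ester into the C2 hydroxymethyl group and cleaves the aryl pivalate in the same operation; fast reduction at low temperature should leave the C3 centre untouched, and the descriptor changes only because the priorities change.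

**Step 8**
Reactants: 9 5-(benzyloxy)-2-[(2R,3R)-3-(hydroxymethyl)-6-(triisopropylsilyloxy)-2,3-dihydrobenzofuran-2-yl]phenol
Product: 10 (6aR,11aR)-3-(benzyloxy)-9-(triisopropylsilyloxy)-6a,11a-dihydro-6H-benzofuro[3,2-c]chromene (cis-pterocarpan)
Conditions: PPh3, DIAD, THF, 0 °C
Reagents that add atoms: none
Why: Intramolecular Mitsunobu etherification (6-exo-tet) in which the ring A phenol displaces the activated primary alcohol to form O1–C2; no stereocentre reacts, and the cis arrangement from step 6 is what allows the cis ring fusion.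

**Step 9**
Reactants: 10 (6aR,11aR)-3-(benzyloxy)-9-(triisopropylsilyloxy)-6a,11a-dihydro-6H-benzofuro[3,2-c]chromene
Product: 12 (3R)-3-[2-hydroxy-4-(triisopropylsilyloxy)phenyl]chroman-7-ol, via 3-hydroxypterocarpan 11 (not isolated)
Conditions: H2 (1–4 atm), 10% Pd/C, EtOAc–EtOH, rt
Reagents that add atoms: none
Why: Catalytic hydrogenolysis should first remove the O-benzyl group and then cleave the benzylic C4–O2' aryl ether of the pterocarpan, the classical pterocarpan-to-2'-hydroxyisoflavan reduction; C3 is not involved and keeps its configuration.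

**Step 10**
Reactants: 12 (3R)-3-[2-hydroxy-4-(triisopropylsilyloxy)phenyl]chroman-7-ol
Product: 13 (3R)-3-[2-(pivaloyloxy)-4-(triisopropylsilyloxy)phenyl]chroman-7-yl pivalate
Conditions: PivCl (excess), Et3N, DMAP, CH2Cl2, rt
Reagents that add atoms: pivaloyl chloride, CC(C)(C)C(Cl)=O
Why: Exhaustive DMAP-catalysed acylation of both free phenols, so no selectivity is required; the pivalates tolerate fluoride, carbonate and heat in steps 11–13 and the one at O2' shields C3'.

**Step 11**
Reactants: 13 (3R)-3-[2-(pivaloyloxy)-4-(triisopropylsilyloxy)phenyl]chroman-7-yl pivalate; 14 prenyl bromide (1-bromo-3-methylbut-2-ene)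
Product: 16 (3R)-3-[4-(3-methylbut-2-enyloxy)-2-(pivaloyloxy)phenyl]chroman-7-yl pivalate, via caesium 4'-phenoxide 15 (not isolated)
Conditions: CsF, prenyl bromide, DMF, rt
Reagents that add atoms: none
Why: Fluoride cleaves the aryl silyl ether and the resulting phenoxide is alkylated in situ at the primary allylic carbon (one-pot desilylation and Williamson etherification), so the 4'-oxygen is prenylated without competition from any other phenol.

**Step 12**
Reactants: 16 (3R)-3-[4-(3-methylbut-2-enyloxy)-2-(pivaloyloxy)phenyl]chroman-7-yl pivalate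
Product: 18 (3R)-3-[4-hydroxy-5-(2-methylbut-3-en-2-yl)-2-(pivaloyloxy)phenyl]chroman-7-yl pivalate, via Claisen dienone 17 (not isolated)
Conditions: PhNEt2, 180 °C, sealed tube, Ar; stopped at full conversion
Reagents that add atoms: none
Why: Aromatic Claisen rearrangement ([3,3]-sigmatropic shift, then tautomerisation) delivers the allyl unit with inversion as the 1,1-dimethylallyl group to C5', because C3' lies between two oxygen substituents, is shielded by the pivaloyloxy group and would have to accept a quaternary carbon, while the para position C1' is blocked.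

**Step 13**
Reactants: 18 (3R)-3-[4-hydroxy-5-(2-methylbut-3-en-2-yl)-2-(pivaloyloxy)phenyl]chroman-7-yl pivalate; 14 prenyl bromide
Product: 19 (3R)-3-[5-(2-methylbut-3-en-2-yl)-4-(3-methylbut-2-enyloxy)-2-(pivaloyloxy)phenyl]chroman-7-yl pivalate
Conditions: Cs2CO3, DMF, rt
Reagents that add atoms: none
Why: Williamson etherification of the only free phenol; the caesium phenoxide in DMF is reactive enough to overcome the neighbouring tert-alkyl group, and the aryl pivalates are stable to anhydrous carbonate.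

**Step 14**
Reactants: 19 (3R)-3-[5-(2-methylbut-3-en-2-yl)-4-(3-methylbut-2-enyloxy)-2-(pivaloyloxy)phenyl]chroman-7-yl pivalate
Product: 20 Manuifolin D, (3R)-3-[2-hydroxy-5-(2-methylbut-3-en-2-yl)-4-(3-methylbut-2-enyloxy)phenyl]chroman-7-ol
Conditions: LiAlH4, THF, 0 °C; Rochelle salt work-up
Reagents that add atoms: none
Why: Reductive cleavage of both aryl pivalates frees the 7- and 2'-phenols under non-acidic conditions that leave the aryl prenyl ether, the terminal alkene and C3 untouched.

**Compound list**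

1 | 4-(benzyloxy)-2-hydroxybenzaldehyde | O=Cc1ccc(OCc2ccccc2)cc1O | starting material
2 | 5-(benzyloxy)-2-formylphenyl pivalate | CC(C)(C)C(=O)Oc1cc(OCc2ccccc2)ccc1C=O | intermediate
3 | 5-(benzyloxy)-2-(hydroxymethyl)phenyl pivalate | CC(C)(C)C(=O)Oc1cc(OCc2ccccc2)ccc1CO | intermediate
4 | methyl 2-(2,4-dihydroxyphenyl)acetate | COC(=O)Cc1ccc(O)cc1O | starting material
5 | methyl 2-[2-hydroxy-4-(triisopropylsilyloxy)phenyl]acetate | COC(=O)Cc1ccc(O[Si](C(C)C)(C(C)C)C(C)C)cc1O | intermediate
6 | methyl 2-{2-[4-(benzyloxy)-2-(pivaloyloxy)benzyloxy]-4-(triisopropylsilyloxy)phenyl}acetate | COC(=O)Cc1ccc(O[Si](C(C)C)(C(C)C)C(C)C)cc1OCc1ccc(OCc2ccccc2)cc1OC(=O)C(C)(C)C | intermediate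
7 | methyl 2-diazo-2-{2-[4-(benzyloxy)-2-(pivaloyloxy)benzyloxy]-4-(triisopropylsilyloxy)phenyl}acetate | COC(=O)C(=[N+]=[N-])c1ccc(O[Si](C(C)C)(C(C)C)C(C)C)cc1OCc1ccc(OCc2ccccc2)cc1OC(=O)C(C)(C)C | intermediate
8 | methyl (2R,3S)-2-[4-(benzyloxy)-2-(pivaloyloxy)phenyl]-6-(triisopropylsilyloxy)-2,3-dihydrobenzofuran-3-carboxylate (cis) | COC(=O)[C@H]1c2ccc(O[Si](C(C)C)(C(C)C)C(C)C)cc2O[C@H]1c1ccc(OCc2ccccc2)cc1OC(=O)C(C)(C)C | intermediate
9 | 5-(benzyloxy)-2-[(2R,3R)-3-(hydroxymethyl)-6-(triisopropylsilyloxy)-2,3-dihydrobenzofuran-2-yl]phenol (cis) | OC[C@H]1c2ccc(O[Si](C(C)C)(C(C)C)C(C)C)cc2O[C@H]1c1ccc(OCc2ccccc2)cc1O | intermediate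
10 | (6aR,11aR)-3-(benzyloxy)-9-(triisopropylsilyloxy)-6a,11a-dihydro-6H-benzofuro[3,2-c]chromene | O1C[C@H]2c3ccc(O[Si](C(C)C)(C(C)C)C(C)C)cc3O[C@H]2c2ccc(OCc3ccccc3)cc21 | intermediate
11 | (6aR,11aR)-9-(triisopropylsilyloxy)-6a,11a-dihydro-6H-benzofuro[3,2-c]chromen-3-ol (not isolated) | O1C[C@H]2c3ccc(O[Si](C(C)C)(C(C)C)C(C)C)cc3O[C@H]2c2ccc(O)cc21 | intermediate
12 | (3R)-3-[2-hydroxy-4-(triisopropylsilyloxy)phenyl]chroman-7-ol | Oc1cc(O[Si](C(C)C)(C(C)C)C(C)C)ccc1[C@@H]1COc2cc(O)ccc2C1 | intermediate
13 | (3R)-3-[2-(pivaloyloxy)-4-(triisopropylsilyloxy)phenyl]chroman-7-yl pivalate | CC(C)(C)C(=O)Oc1cc(O[Si](C(C)C)(C(C)C)C(C)C)ccc1[C@@H]1COc2cc(OC(=O)C(C)(C)C)ccc2C1 | intermediate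
14 | prenyl bromide (1-bromo-3-methylbut-2-ene) | CC(C)=CCBr | starting material
15 | caesium 4-[(3R)-7-(pivaloyloxy)chroman-3-yl]-3-(pivaloyloxy)phenoxide (not isolated) | [Cs+].[O-]c1ccc([C@@H]2COc3cc(OC(=O)C(C)(C)C)ccc3C2)c(OC(=O)C(C)(C)C)c1 | intermediate
16 | (3R)-3-[4-(3-methylbut-2-enyloxy)-2-(pivaloyloxy)phenyl]chroman-7-yl pivalate | CC(C)=CCOc1ccc([C@@H]2COc3cc(OC(=O)C(C)(C)C)ccc3C2)c(OC(=O)C(C)(C)C)c1 | intermediate
17 | (3R)-3-[3-(2-methylbut-3-en-2-yl)-4-oxo-6-(pivaloyloxy)cyclohexa-1,5-dien-1-yl]chroman-7-yl pivalate (ring sp3 centre undefined; not isolated) | O=C1C=C(OC(=O)C(C)(C)C)C([C@@H]2COc3cc(OC(=O)C(C)(C)C)ccc3C2)=CC1C(C)(C)C=C | intermediate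
18 | (3R)-3-[4-hydroxy-5-(2-methylbut-3-en-2-yl)-2-(pivaloyloxy)phenyl]chroman-7-yl pivalate | C=CC(C)(C)c1cc([C@@H]2COc3cc(OC(=O)C(C)(C)C)ccc3C2)c(OC(=O)C(C)(C)C)cc1O | intermediate
19 | (3R)-3-[5-(2-methylbut-3-en-2-yl)-4-(3-methylbut-2-enyloxy)-2-(pivaloyloxy)phenyl]chroman-7-yl pivalate | C=CC(C)(C)c1cc([C@@H]2COc3cc(OC(=O)C(C)(C)C)ccc3C2)c(OC(=O)C(C)(C)C)cc1OCC=C(C)C | intermediate
20 | Manuifolin D, (3R)-3-[2-hydroxy-5-(2-methylbut-3-en-2-yl)-4-(3-methylbut-2-enyloxy)phenyl]chroman-7-ol | C=CC(C)(C)c1cc([C@@H]2COc3cc(O)ccc3C2)c(O)cc1OCC=C(C)C | target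

**Totals.** Total steps: 14. Longest linear sequence: 13 steps (from 1 through steps 1, 2 and 4–14); the ring B branch from 4 joins at step 4.

**Steps most likely to fail**

1. **Step 6.** The ortho-pivaloyloxy group next to the reacting CH2 may erode enantio- or cis-selectivity. The carbene may also be diverted into attack on ring A or into dimerisation, and the cis ester may epimerise on handling. Fallback (auxiliary-controlled alkylation in place of the carbene step), setting out from 5 and 3 and returning at 12: phenol 5 would be O-benzylated (BnBr, K2CO3, acetone) to methyl 2-[2-(benzyloxy)-4-(triisopropylsilyloxy)phenyl]acetate F1. Hydrolysis with Me3SnOH would give 2-[2-(benzyloxy)-4-(triisopropylsilyloxy)phenyl]acetic acid F2. Its pivaloyl mixed anhydride would acylate lithiated (R)-4-benzyloxazolidin-2-one to give (4R)-4-benzyl-3-{2-[2-(benzyloxy)-4-(triisopropylsilyloxy)phenyl]acetyl}oxazolidin-2-one F3. Alcohol 3 would be converted by Appel bromination (CBr4, PPh3) into 5-(benzyloxy)-2-(bromomethyl)phenyl pivalate F4. The sodium enolate of F3 (NaN(SiMe3)2, THF, −78 °C) should be alkylated by F4 on the face opposite the auxiliary benzyl group to give (4R)-4-benzyl-3-{(2R)-2-[2-(benzyloxy)-4-(triisopropylsilyloxy)phenyl]-3-[4-(benzyloxy)-2-(pivaloyloxy)phenyl]propanoyl}oxazolidin-2-one F5. LiAlH4 would remove auxiliary and pivalate to give 5-(benzyloxy)-2-{(2R)-2-[2-(benzyloxy)-4-(triisopropylsilyloxy)phenyl]-3-hydroxypropyl}phenol F6. Mitsunobu closure would give (3R)-7-(benzyloxy)-3-[2-(benzyloxy)-4-(triisopropylsilyloxy)phenyl]chroman F7, and hydrogenolysis of both benzyl ethers (H2, Pd/C) would give 12.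

2. **Step 12.** Part of the rearrangement may go to C3'. At the temperature required, the product phenol may also isomerise further (abnormal Claisen pathway) or the ether may lose isoprene. Fallback (cross-coupling in place of the sigmatropic step), setting out from 13 and returning at 18: buffered desilylation (TBAF, AcOH, THF) would give (3R)-3-[4-hydroxy-2-(pivaloyloxy)phenyl]chroman-7-yl pivalate F8. Ortho-bromination of this phenol (NBS, CH2Cl2, −40 °C) at the open, less hindered C5' would give (3R)-3-[5-bromo-4-hydroxy-2-(pivaloyloxy)phenyl]chroman-7-yl pivalate F9. A ligand-controlled, branch-selective Suzuki–Miyaura coupling with prenylboronic acid pinacol ester (Pd(OAc)2, bulky dialkylbiarylphosphine, K3PO4, aqueous THF) should then install the 1,1-dimethylallyl group and give 18.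

3. **Step 3.** Discrimination between the two phenols may be incomplete, giving a mixture of the 4-O-silyl, 2-O-silyl and bis-silyl ethers. Fallback (tying up the 2-hydroxyl as a lactone), setting out from 4 and returning at 5: acid-catalysed lactonisation (TsOH, toluene, reflux, removal of methanol) would give 6-hydroxybenzofuran-2(3H)-one F10. Silylation of its only hydroxyl (TIPSOTf, 2,6-lutidine, CH2Cl2, −78 °C) would give 6-(triisopropylsilyloxy)benzofuran-2(3H)-one F11. Mild methanolysis of the lactone (MeOH, cat. Et3N, rt) would give 5 with unambiguous regiochemistry.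

**Further compounds**

F1 | step 6 | methyl 2-[2-(benzyloxy)-4-(triisopropylsilyloxy)phenyl]acetate | COC(=O)Cc1ccc(O[Si](C(C)C)(C(C)C)C(C)C)cc1OCc1ccccc1
F2 | step 6 | 2-[2-(benzyloxy)-4-(triisopropylsilyloxy)phenyl]acetic acid | OC(=O)Cc1ccc(O[Si](C(C)C)(C(C)C)C(C)C)cc1OCc1ccccc1
F3 | step 6 | (4R)-4-benzyl-3-{2-[2-(benzyloxy)-4-(triisopropylsilyloxy)phenyl]acetyl}oxazolidin-2-one | O=C1OC[C@@H](Cc2ccccc2)N1C(=O)Cc1ccc(O[Si](C(C)C)(C(C)C)C(C)C)cc1OCc1ccccc1
F4 | step 6 | 5-(benzyloxy)-2-(bromomethyl)phenyl pivalate | CC(C)(C)C(=O)Oc1cc(OCc2ccccc2)ccc1CBr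
F5 | step 6 | (4R)-4-benzyl-3-{(2R)-2-[2-(benzyloxy)-4-(triisopropylsilyloxy)phenyl]-3-[4-(benzyloxy)-2-(pivaloyloxy)phenyl]propanoyl}oxazolidin-2-one | O=C1OC[C@@H](Cc2ccccc2)N1C(=O)[C@H](Cc1ccc(OCc2ccccc2)cc1OC(=O)C(C)(C)C)c1ccc(O[Si](C(C)C)(C(C)C)C(C)C)cc1OCc1ccccc1
F6 | step 6 | 5-(benzyloxy)-2-{(2R)-2-[2-(benzyloxy)-4-(triisopropylsilyloxy)phenyl]-3-hydroxypropyl}phenol | OC[C@H](Cc1ccc(OCc2ccccc2)cc1O)c1ccc(O[Si](C(C)C)(C(C)C)C(C)C)cc1OCc1ccccc1
F7 | step 6 | (3R)-7-(benzyloxy)-3-[2-(benzyloxy)-4-(triisopropylsilyloxy)phenyl]chroman | c1ccccc1COc1cc(O[Si](C(C)C)(C(C)C)C(C)C)ccc1[C@@H]1COc2cc(OCc3ccccc3)ccc2C1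
F8 | step 12 | (3R)-3-[4-hydroxy-2-(pivaloyloxy)phenyl]chroman-7-yl pivalate | Oc1ccc([C@@H]2COc3cc(OC(=O)C(C)(C)C)ccc3C2)c(OC(=O)C(C)(C)C)c1
F9 | step 12 | (3R)-3-[5-bromo-4-hydroxy-2-(pivaloyloxy)phenyl]chroman-7-yl pivalate | Oc1cc(OC(=O)C(C)(C)C)c([C@@H]2COc3cc(OC(=O)C(C)(C)C)ccc3C2)cc1Br
F10 | step 3 | 6-hydroxybenzofuran-2(3H)-one | O=C1Cc2ccc(O)cc2O1
F11 | step 3 | 6-(triisopropylsilyloxy)benzofuran-2(3H)-one | O=C1Cc2ccc(O[Si](C(C)C)(C(C)C)C(C)C)cc2O1
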